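## Structural features

The target is a pentacyclic depsidone. Ring A is a 4-methoxy-6-(2-oxoheptyl)benzoyl unit, and ring B is a fully substituted phenol arene except for one C–H. The two arenes are joined twice on neighbouring carbons of ring B, by an aryl ester and by a diaryl ether, which closes the seven-membered dioxepinone ring C. Ring B is also fused to a δ-lactone, ring D (an isochroman-1-one, whose numbering is used for ring B below); C3 of ring D is the spiro carbon of the 6-methyltetrahydropyran ring E and is both a ketal carbon and an acyloxy carbon. The two stereocentres, the spiro carbon (S) and the methyl carbinol (R), are not adjacent but 1,3-related across the ring E oxygen. With the methyl group equatorial, the S configuration places the lactone oxygen axial on ring E, the anomerically preferred arrangement, so the spiro centre can be set by equilibration. The fragile groups are the aryl ester of ring C (an active ester, open to acyl transfer), the ketal-type lactone of rings D and E (acid), and the benzyl ketone of the side chain, whose enol or enolate can reach the ring A carbonyl and close an isocoumarin with expulsion of ring B. The real difficulty is ring B: three oxygens with three different roles (ether oxygen at C5, ester oxygen at C6, chelated phenol at C8), and a tri-ortho-substituted diaryl ether held in a seven-membered ring. The key step uses the fact that the oxygens at C5, C6 and C8 flank the carboxyl-bearing C8a and the chain-bearing C4a, which is the imprint of a 1,3,4-trioxygenated butadiene on an alkynoate, and that C4 and C3 together stand at the oxidation level of a second triple bond carried by the dienophile.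

## Logic of the disconnections

31 to 30: only the side-chain carbonyl is changed, into its ethylene ketal. The free ketone has acidic benzylic α-hydrogens next to an aryl ester and would not survive base. The forward step must be an acid hydrolysis mild enough to spare ring C and the spiroketal lactone.

30 to 29: the diaryl ether C–O bond between O5 of ring B and the ring A carbon ortho to the carbonyl is cut, opening ring C. With the ester kept as a tether, the most hindered bond of the molecule is formed intramolecularly, and ring A becomes a plain 2-fluorobenzoate. The forward step needs the C5 phenoxide to attack the C–F carbon faster than the ester carbonyl.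

29 to 28, then to 18 and 26: the benzyl group is put back on O5 and the ester C–O bond at O6 is cut. This gives two fragments of similar size, and O6 of 18 is the only unchelated phenol, so it can be acylated selectively. The forward step needs activation of the hindered acid 26 without acid that would open its ketal, which is done through 27.

18 to 16, then to 15: both C–O bonds at the spiro carbon are cut and C3/C4 return to a triple bond, with the lactone carbonyl returning to a methyl ester. Rings D and E and the spiro centre disappear, leaving only the carbinol stereocentre. The forward step needs attack of the hydroxyl at the alkyne carbon remote from the arene (through 17) and equilibrating conditions for the spiro centre.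

15 to 3 and 12 (key disconnection): the C1–C6 and C2–C3 bonds of the benzoate ring of 15 are cut. All six substituents of ring B, already differentiated, arise from two acyclic partners, through 13 and 14. The forward step needs regiocontrol, reaction at the ester-bound triple bond only, and a single direction of aromatisation.

3 to 2 to 1: two O–Si bonds are cut. The diene is the doubly enol-silylated form of a commercial β-keto ester. The forward steps need γ-deprotonation of 2 and exclusion of moisture.

12 to 9 and 11, and 11 to 10: the C4–C5 sp–sp bond of the diynoate is cut, and then the C–Br bond of 11. This separates the ester-bearing C3 unit from the chiral chain. The forward coupling must be faster than addition of the base to 11.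

9 to 8 to 7, then to 4 and 5 (through 6): after the two silyl changes, the C3–C4 bond of the heptynol chain is cut. The carbinol stereocentre comes unchanged from 5. The forward step needs a carbon nucleophile without an acidic acetylenic hydrogen, hence the C-silyl group in 4.

26 to 24 (through 25), to 23, to 22, then to 19 and 20 (through 21): the aryl–carboxyl bond, the aryl–bromine bond, the ketal and the benzyl–acyl bond are cut in turn. Ring A is traced to a commercial benzyl bromide and an acid chloride. The forward steps need bromination para to the methoxy group and a low temperature for 25.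

## Other disconnections considered

Alternative 1: The cut is in ring C, at the aryl–carbonyl bond of ring A and the acyl–oxygen bond to ring B, so that the ester carbon comes from carbon monoxide. In the forward step the ortho-iodo diaryl ether A1, with the C6 phenol of ring B free, would be treated with Pd(OAc)2 and Xantphos under CO. Oxidative addition of zerovalent palladium into the C–I bond, CO insertion and capture of the acylpalladium by the phenol would give the ketal-protected depsidone A2, which has the same structure as 30.
- In its favour: the ester appears only after the ether is in place, so no catechol monoester meets base and an acyl shift between O5 and O6 is excluded. On this point it is better than the chosen plan. Ring A also needs no carboxyl group and no activation of a hindered acid.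
- Against it: A1 is a tri-ortho-substituted diaryl ether that must first be made intermolecularly at the most hindered oxygen of ring B, with O6 masked and later unmasked. The iodide is flanked by the aryloxy group and the ketal-bearing CH2, so oxidative addition and insertion should be slow and hydrodehalogenation could compete. A seven-membered lactone from an acylpalladium is a less favourable closure than the five- and six-membered cases.
- Comparison: on ring B the two plans are equal, since A1 could be reached from 18. In mildness of the ring C closure they are about equal. In step count the alternative should be two to three steps longer because of the protecting-group changes and the intermolecular ether synthesis.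

Alternative 2: The cut is at the C4–C3 bond (benzylic carbon to spiro carbon) and at the lactone acyl–oxygen bond. In the forward step LiN(i-Pr)2 would deprotonate the benzylic methyl of the toluate A3, the anion would add to the carbonyl of the lactone A4, and the resulting alkoxide would close on the neighbouring methyl ester to give the spiroketal lactone A5.
- In its favour: one operation forms a C–C bond and ring D while keeping ring E. The carbinol comes from the chiral pool as in the chosen plan, and the spiro centre is again under thermodynamic control (equal). No precious metal and no alkyne chemistry are needed (better). A5 already carries the three oxygens in differentiated form, which suits an ether-first endgame.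
- Against it: the hexasubstituted, triply differentiated arene A3 must be built by stepwise substitution of a benzene, which is exactly the crowding that the cycloaddition removes. The first adduct is a benzyl ketone more acidic than A3 and would quench the anion, A4 can be enolised, and lactonisation on a di-ortho-substituted ester may need a separate acid step.
- Comparison: the key step forms one C–C bond where the chosen step forms two and a ring. Convergence is similar. The route should be longer overall because of A3, but it avoids the site-selectivity questions of a diynoate.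

Alternative 3: The cut is at the diaryl ether C–O bond and at the aryl–carboxyl bond of ring A. In the forward step CsF would release an aryne from the silyl triflate A6, the cesium phenoxide of A7 would add to the aryne carbon remote from the side chain, and the aryl anion would be trapped by CO2 to give the 2-aryloxybenzoic acid A8, with no ring closed.
- In its favour: it is free of transition metals and forms the hindered diaryl ether under conditions where substitution or copper coupling struggle. It installs the carboxyl group in the same operation and is highly convergent (better on these points). No acyl group is present on ring B, so acyl shift is excluded (better).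
- Against it: the direction of phenoxide addition to a 3-alkyl-5-methoxy aryne rests on a modest steric and inductive bias. Protonation of the aryl anion can outrun carboxylation. The phenoxide can be carbonated by CO2 and lose nucleophilicity. A6 and A7 each need several steps, including the protection pattern of ring B, and a seven-membered lactonisation of a hindered acid still follows.
- Comparison: it is equal in its need for the ketal mask and in the origin of the stereocentres. It is better in convergence. It is worse in regiochemical certainty and should be longer in total steps.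

Key step: step 8

Remark on the chemistry: 4-bromobut-1-yne is used in its commercial C-trimethylsilyl form 4, because an acetylenic C–H would quench the Grignard reagent; the S spiro configuration is taken to be the thermodynamically preferred one (lactone oxygen axial, methyl equatorial on ring E).

## Route

Step 1
Reactants: 1 ethyl 4-(benzyloxy)-3-oxobutanoate
Product: 2 ethyl 4-(benzyloxy)-3-[(trimethylsilyl)oxy]but-2-enoate
Conditions: Me3SiCl, Et3N, toluene, rt
Reagents that add atoms: chlorotrimethylsilane, C[Si](C)(C)Cl
Why: Silyl enol ether formation: the enolised β-keto ester is O-silylated at the ketone oxygen, the standard first stage of a Chan-type diene synthesis; the benzyl ether and ester are inert.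

Step 2
Reactants: 2 ethyl 4-(benzyloxy)-3-[(trimethylsilyl)oxy]but-2-enoate
Product: 3 4-(benzyloxy)-1-ethoxy-1,3-bis[(trimethylsilyl)oxy]buta-1,3-diene
Conditions: LiN(i-Pr)2, THF, −78 °C; Me3SiCl, −78 °C to rt; filtration under argon, no chromatography
Reagents that add atoms: chlorotrimethylsilane, C[Si](C)(C)Cl
Why: Kinetic γ-deprotonation at the CH2OBn carbon gives the extended enolate, which is O-silylated at the ester oxygen to the 1,3-bis(silyloxy)diene; the 3Z geometry (benzyloxy outside the s-cis diene) is expected, and the moisture-sensitive diene is used at once.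

Step 3
Reactants: 4 (4-bromobut-1-yn-1-yl)trimethylsilane; 5 (R)-2-methyloxirane
Product: 7 (R)-7-(trimethylsilyl)hept-6-yn-2-ol, via Grignard reagent 6 (not isolated)
Conditions: Mg, THF, rt; then CuI (10 mol %), 5, THF, −40 to 0 °C; NH4Cl (aq)
Reagents that add atoms: none
Why: Copper-catalysed SN2 opening of the epoxide by the homopropargyl Grignard reagent at the unsubstituted carbon; the C–O bond of the stereocentre is not touched, so the R configuration of 5 is carried into the carbinol.

Step 4
Reactants: 7 (R)-7-(trimethylsilyl)hept-6-yn-2-ol
Product: 8 (R)-tert-butyldimethyl{[7-(trimethylsilyl)hept-6-yn-2-yl]oxy}silane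
Conditions: t-BuMe2SiCl, imidazole, DMF, rt
Reagents that add atoms: tert-butyldimethylsilyl chloride, CC(C)(C)[Si](C)(C)Cl
Why: Standard silylation of a secondary alcohol; the ether is needed later so that the hydroxyl neither consumes diene 3 nor adds to the diynoate.

Step 5
Reactants: 8 (R)-tert-butyldimethyl{[7-(trimethylsilyl)hept-6-yn-2-yl]oxy}silane
Product: 9 (R)-tert-butyl(hept-6-yn-2-yloxy)dimethylsilane
Conditions: K2CO3 (cat.), MeOH, rt
Reagents that add atoms: none
Why: Methanolysis of the alkynyl C–Si bond by catalytic methoxide; the alkyl silyl ether is stable to these conditions.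

Step 6
Reactants: 10 methyl propiolate
Product: 11 methyl 3-bromopropiolate
Conditions: N-bromosuccinimide, AgNO3 (10 mol %), acetone, rt
Reagents that add atoms: N-bromosuccinimide, O=C1CCC(=O)N1Br
Why: Silver-catalysed electrophilic bromination of a terminal alkyne, the standard preparation of this bromoalkynoate; 11 is a lachrymator and is used as a solution without storage.

Step 7
Reactants: 9 (R)-tert-butyl(hept-6-yn-2-yloxy)dimethylsilane; 11 methyl 3-bromopropiolate
Product: 12 methyl (R)-9-[(tert-butyldimethylsilyl)oxy]deca-2,4-diynoate
Conditions: CuI (5 mol %), PdCl2(PPh3)2 (2 mol %), i-Pr2NH, THF, 0 °C, slow addition of 11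
Reagents that add atoms: none
Why: Cadiot–Chodkiewicz-type C(sp)–C(sp) heterocoupling of a terminal alkyne with a 1-bromoalkyne through the copper acetylide, with palladium co-catalysis and a hindered amine so that conjugate addition of the base to the electrophilic bromoalkynoate stays slow; slow addition limits homocoupling.

Step 8
Reactants: 3 4-(benzyloxy)-1-ethoxy-1,3-bis[(trimethylsilyl)oxy]buta-1,3-diene; 12 methyl (R)-9-[(tert-butyldimethylsilyl)oxy]deca-2,4-diynoate
Product: 15 methyl 3-(benzyloxy)-2-[(6R)-6-(tert-butyldimethylsilyloxy)hept-1-yn-1-yl]-4,6-dihydroxybenzoate, via cyclohexa-1,4-diene cycloadduct 13 (not isolated), via bis(trimethylsilyl) aryl ether 14 (not isolated)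
Conditions: 3 (1.5 equiv), toluene, 80 °C; then 0.5 M HCl, THF, 0 °C
Reagents that add atoms: none
Why: This is a normal-demand Diels–Alder benzannulation, the known reaction of 1-alkoxy-1,3-bis(silyloxy)butadienes with alkynoates to give 4-hydroxysalicylates (or its stepwise Mukaiyama–Michael/Claisen equivalent): the benzyloxy-bearing terminus C4 of 3, the carbon of highest HOMO coefficient, bonds to C3 of 12 (β to the ester) and the ketene acetal carbon C1 of 3 bonds to C2 of 12, giving cyclohexa-1,4-diene 13. Ring B closes in this single intermolecular [4+2] event, suprafacial on both partners through the s-cis diene, so no separate cyclisation mode has to be chosen. Adduct 13 cannot aromatise by losing benzyl alcohol because its ketal carbon carries no hydrogen; 1,4-elimination of ethoxytrimethylsilane (ethoxy from C6, hydrogen from C3 of 13) is the only path and gives 14, which the cold acid work-up desilylates at the two aryl oxygens only. No stereocentre is created: the two sp3 carbons of 13 are erased on aromatisation, and the R carbinol of 12, four atoms from the reacting alkyne, is a spectator. Regioselectivity rests on matched polarisation (nucleophilic diene terminus, electrophilic ynoate β-carbon). Chemoselectivity for the C2–C3 triple bond rests on its direct ester activation, since the remote triple bond is only vinylogously activated and attack at C5 offers no six-membered closure. The silyl ether on the carbinol is part of the design: a free hydroxyl would be silylated by 3 and could add to C5 of the diynoate.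

Step 9
Reactants: 15 methyl 3-(benzyloxy)-2-[(6R)-6-(tert-butyldimethylsilyloxy)hept-1-yn-1-yl]-4,6-dihydroxybenzoate
Product: 16 methyl 3-(benzyloxy)-4,6-dihydroxy-2-[(6R)-6-hydroxyhept-1-yn-1-yl]benzoate
Conditions: HF·pyridine, THF, 0 °C to rt
Reagents that add atoms: none
Why: Fluoride cleavage of the secondary silyl ether under buffered acidic conditions; phenols, ester, benzyl ether and alkyne are inert to this reagent.

Step 10
Reactants: 16 methyl 3-(benzyloxy)-4,6-dihydroxy-2-[(6R)-6-hydroxyhept-1-yn-1-yl]benzoate
Product: 18 (3S,6'R)-5-(benzyloxy)-6,8-dihydroxy-6'-methylspiro[isochromane-3,2'-oxan]-1-one, via enol ether 17 (not isolated)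
Conditions: Ph3PAuNTf2 (5 mol %), H2O (2 equiv), CH2Cl2, rt; then p-TsOH·H2O (10 mol %), rt
Reagents that add atoms: water, O
Why: Gold-catalysed alkynol cycloisomerisation combined with lactonisation (the known tandem hydroalkoxylation/spiroketal-lactone formation of ortho-alkynyl benzoates): monovalent gold activates the alkyne, the hydroxyl attacks the carbon remote from the arene in 6-exo-dig fashion to give 17, and protonation gives a cyclic oxocarbenium ion that is captured by water and the neighbouring methyl ester with loss of methanol. The spiro centre is set under thermodynamic control during the acid equilibration: with the methyl equatorial on ring E the lactone oxygen takes the axial (anomeric) position, which is the S configuration.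

Step 11
Reactants: 19 1-(bromomethyl)-3-fluoro-5-methoxybenzene; 20 hexanoyl chloride
Product: 22 1-(3-fluoro-5-methoxyphenyl)heptan-2-one, via benzylzinc bromide 21 (not isolated)
Conditions: Zn, LiCl, THF, rt; then 20, Pd(PPh3)4 (2 mol %), THF, 0 °C to rt
Reagents that add atoms: none
Why: Zinc insertion into the benzylic bromide followed by palladium-catalysed Negishi acylation with the acid chloride gives the benzyl ketone without over-addition; the aryl fluoride and methyl ether are inert.

Step 12
Reactants: 22 1-(3-fluoro-5-methoxyphenyl)heptan-2-one
Product: 23 2-(3-fluoro-5-methoxybenzyl)-2-pentyl-1,3-dioxolane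
Conditions: HOCH2CH2OH, p-TsOH·H2O (cat.), toluene, reflux, Dean–Stark
Reagents that add atoms: ethylene glycol, OCCO
Why: Acid-catalysed ketalisation with azeotropic removal of water; the mask removes the acidic benzylic α-hydrogens that would later allow enolate attack on the aryl ester (isocoumarin formation).

Step 13
Reactants: 23 2-(3-fluoro-5-methoxybenzyl)-2-pentyl-1,3-dioxolane
Product: 24 2-(2-bromo-3-fluoro-5-methoxybenzyl)-2-pentyl-1,3-dioxolane
Conditions: N-bromosuccinimide, MeCN, 0 °C to rt, dark
Reagents that add atoms: N-bromosuccinimide, O=C1CCC(=O)N1Br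
Why: Electrophilic aromatic bromination with N-bromosuccinimide in acetonitrile, which is para-selective for anisoles; the position para to methoxy lies between the small fluorine and the CH2 group and is also ortho to fluorine, and the ketal is stable because no HBr is released.

Step 14
Reactants: 24 2-(2-bromo-3-fluoro-5-methoxybenzyl)-2-pentyl-1,3-dioxolane
Product: 26 2-fluoro-4-methoxy-6-[(2-pentyl-1,3-dioxolan-2-yl)methyl]benzoic acid, via aryllithium 25 (not isolated)
Conditions: n-BuLi, THF, −78 °C; CO2, −78 °C to rt; NH4Cl (aq), then citric acid to pH 4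
Reagents that add atoms: carbon dioxide, O=C=O
Why: Bromine–lithium exchange at −78 °C, faster than any deprotonation, followed by carboxylation of the aryllithium; the low temperature keeps the ortho-fluoro aryllithium from losing LiF to an aryne, and the weakly acidic work-up spares the ketal.

Step 15
Reactants: 26 2-fluoro-4-methoxy-6-[(2-pentyl-1,3-dioxolan-2-yl)methyl]benzoic acid; 18 (3S,6'R)-5-(benzyloxy)-6,8-dihydroxy-6'-methylspiro[isochromane-3,2'-oxan]-1-one
Product: 28 (3S,6'R)-5-(benzyloxy)-8-hydroxy-6'-methyl-1-oxospiro[isochromane-3,2'-oxan]-6-yl 2-fluoro-4-methoxy-6-[(2-pentyl-1,3-dioxolan-2-yl)methyl]benzoate, via acid chloride 27 (not isolated)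
Conditions: 1-chloro-N,N,2-trimethylprop-1-en-1-amine, CH2Cl2, 0 °C to rt; then 18, Et3N, DMAP (cat.), CH2Cl2, 0 °C to rt
Reagents that add atoms: none
Why: Acid chloride formation under neutral conditions (Ghosez reagent, no HCl, ketal intact), then DMAP-catalysed acylation of a phenol; the C6 hydroxyl of 18 is the more acidic, unchelated one (para to the lactone carbonyl), whereas the C8 hydroxyl is hydrogen-bonded to the lactone carbonyl, so monoacylation at O6 is expected with one equivalent of 27.

Step 16
Reactants: 28 (3S,6'R)-5-(benzyloxy)-8-hydroxy-6'-methyl-1-oxospiro[isochromane-3,2'-oxan]-6-yl 2-fluoro-4-methoxy-6-[(2-pentyl-1,3-dioxolan-2-yl)methyl]benzoate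
Product: 29 (3S,6'R)-5,8-dihydroxy-6'-methyl-1-oxospiro[isochromane-3,2'-oxan]-6-yl 2-fluoro-4-methoxy-6-[(2-pentyl-1,3-dioxolan-2-yl)methyl]benzoate
Conditions: H2 (1 atm), Pd/C, EtOAc, rt
Reagents that add atoms: none
Why: Hydrogenolysis of the aryl benzyl ether over Pd/C; the aryl fluoride, aryl ester, ketal and spiroketal lactone are not reduced under one atmosphere of hydrogen.

Step 17
Reactants: 29 (3S,6'R)-5,8-dihydroxy-6'-methyl-1-oxospiro[isochromane-3,2'-oxan]-6-yl 2-fluoro-4-methoxy-6-[(2-pentyl-1,3-dioxolan-2-yl)methyl]benzoate
Product: 30 ethylene ketal of the target: the depsidone in which O5 of ring B is bonded to C2 of the ring A benzoyl group, ring A carrying 4-methoxy and 6-[(2-pentyl-1,3-dioxolan-2-yl)methyl], with S spiro carbon and R methyl carbinol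
Conditions: Cs2CO3, DMSO (0.01 M), 70 °C
Reagents that add atoms: none
Why: Intramolecular nucleophilic aromatic substitution through a Meisenheimer intermediate: the C5 phenoxide attacks the fluorine-bearing carbon ortho to the ester carbonyl and closes the seven-membered ring C, the ester serving as activating group and tether. The di-ortho-substituted aroyl carbonyl is shielded, which should slow the competing 1,2-acyl shift to O5, and the ketal keeps the side chain from enolising.

Step 18
Reactants: 30 ethylene ketal of the target
Product: 31 CNP0301127.1, the depsidone with the 2-oxoheptyl side chain on ring A, S spiro carbon and R methyl carbinol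
Conditions: pyridinium p-toluenesulfonate, acetone/H2O (9:1), 50 °C
Reagents that add atoms: water, O
Why: Mild acid-catalysed hydrolysis of the dioxolane to the ketone; the weak acid should leave the aryl ester intact, and any equilibration of the spiroketal returns the same thermodynamically preferred S isomer.

## Compound list

1 | ethyl 4-(benzyloxy)-3-oxobutanoate | CCOC(=O)CC(=O)COCc1ccccc1 | starting material
2 | ethyl 4-(benzyloxy)-3-[(trimethylsilyl)oxy]but-2-enoate (double-bond geometry not defined) | CCOC(=O)C=C(O[Si](C)(C)C)COCc1ccccc1 | intermediate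
3 | 4-(benzyloxy)-1-ethoxy-1,3-bis[(trimethylsilyl)oxy]buta-1,3-diene (3Z expected, drawn without geometry) | CCOC(O[Si](C)(C)C)=CC(O[Si](C)(C)C)=COCc1ccccc1 | intermediate
4 | (4-bromobut-1-yn-1-yl)trimethylsilane | C[Si](C)(C)C#CCCBr | starting material
5 | (R)-2-methyloxirane | C[C@@H]1CO1 | starting material
6 | [4-(trimethylsilyl)but-3-yn-1-yl]magnesium bromide | C[Si](C)(C)C#CCC[Mg]Br | intermediate
7 | (R)-7-(trimethylsilyl)hept-6-yn-2-ol | C[Si](C)(C)C#CCCC[C@@H](C)O | intermediate
8 | (R)-tert-butyldimethyl{[7-(trimethylsilyl)hept-6-yn-2-yl]oxy}silane | C[Si](C)(C)C#CCCC[C@@H](C)O[Si](C)(C)C(C)(C)C | intermediate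
9 | (R)-tert-butyl(hept-6-yn-2-yloxy)dimethylsilane | C#CCCC[C@@H](C)O[Si](C)(C)C(C)(C)C | intermediate
10 | methyl propiolate | C#CC(=O)OC | starting material
11 | methyl 3-bromopropiolate | COC(=O)C#CBr | intermediate
12 | methyl (R)-9-[(tert-butyldimethylsilyl)oxy]deca-2,4-diynoate | COC(=O)C#CC#CCCC[C@@H](C)O[Si](C)(C)C(C)(C)C | intermediate
13 | methyl 3-(benzyloxy)-6-ethoxy-2-[(6R)-6-(tert-butyldimethylsilyloxy)hept-1-yn-1-yl]-4,6-bis[(trimethylsilyl)oxy]cyclohexa-1,4-diene-1-carboxylate (mixture at C3 and C6) | CCOC1(O[Si](C)(C)C)C=C(O[Si](C)(C)C)C(OCc2ccccc2)C(C#CCCC[C@@H](C)O[Si](C)(C)C(C)(C)C)=C1C(=O)OC | intermediate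
14 | methyl 3-(benzyloxy)-2-[(6R)-6-(tert-butyldimethylsilyloxy)hept-1-yn-1-yl]-4,6-bis[(trimethylsilyl)oxy]benzoate | COC(=O)c1c(O[Si](C)(C)C)cc(O[Si](C)(C)C)c(OCc2ccccc2)c1C#CCCC[C@@H](C)O[Si](C)(C)C(C)(C)C | intermediate
15 | methyl 3-(benzyloxy)-2-[(6R)-6-(tert-butyldimethylsilyloxy)hept-1-yn-1-yl]-4,6-dihydroxybenzoate (the 5-benzyloxy-2,4-dihydroxy-6-alkynylbenzoate in the other numbering) | COC(=O)c1c(O)cc(O)c(OCc2ccccc2)c1C#CCCC[C@@H](C)O[Si](C)(C)C(C)(C)C | intermediate
16 | methyl 3-(benzyloxy)-4,6-dihydroxy-2-[(6R)-6-hydroxyhept-1-yn-1-yl]benzoate | COC(=O)c1c(O)cc(O)c(OCc2ccccc2)c1C#CCCC[C@@H](C)O | intermediate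
17 | methyl 3-(benzyloxy)-4,6-dihydroxy-2-{(Z)-[(6R)-6-methyloxan-2-ylidene]methyl}benzoate | COC(=O)c1c(O)cc(O)c(OCc2ccccc2)c1/C=C1/CCC[C@@H](C)O1 | intermediate
18 | (3S,6'R)-5-(benzyloxy)-6,8-dihydroxy-6'-methylspiro[isochromane-3,2'-oxan]-1-one | Oc1cc(O)c2c(c1OCc1ccccc1)C[C@]1(CCC[C@@H](C)O1)OC2=O | intermediate
19 | 1-(bromomethyl)-3-fluoro-5-methoxybenzene | COc1cc(F)cc(CBr)c1 | starting material
20 | hexanoyl chloride | CCCCCC(=O)Cl | starting material
21 | (3-fluoro-5-methoxybenzyl)zinc bromide | COc1cc(F)cc(C[Zn]Br)c1 | intermediate
22 | 1-(3-fluoro-5-methoxyphenyl)heptan-2-one | CCCCCC(=O)Cc1cc(F)cc(OC)c1 | intermediate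
23 | 2-(3-fluoro-5-methoxybenzyl)-2-pentyl-1,3-dioxolane | CCCCCC1(OCCO1)Cc1cc(F)cc(OC)c1 | intermediate
24 | 2-(2-bromo-3-fluoro-5-methoxybenzyl)-2-pentyl-1,3-dioxolane | CCCCCC1(OCCO1)Cc1cc(OC)cc(F)c1Br | intermediate
25 | {2-fluoro-4-methoxy-6-[(2-pentyl-1,3-dioxolan-2-yl)methyl]phenyl}lithium | CCCCCC1(OCCO1)Cc1cc(OC)cc(F)c1[Li] | intermediate
26 | 2-fluoro-4-methoxy-6-[(2-pentyl-1,3-dioxolan-2-yl)methyl]benzoic acid | CCCCCC1(OCCO1)Cc1cc(OC)cc(F)c1C(=O)O | intermediate
27 | 2-fluoro-4-methoxy-6-[(2-pentyl-1,3-dioxolan-2-yl)methyl]benzoyl chloride | CCCCCC1(OCCO1)Cc1cc(OC)cc(F)c1C(=O)Cl | intermediate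
28 | (3S,6'R)-5-(benzyloxy)-8-hydroxy-6'-methyl-1-oxospiro[isochromane-3,2'-oxan]-6-yl 2-fluoro-4-methoxy-6-[(2-pentyl-1,3-dioxolan-2-yl)methyl]benzoate | CCCCCC1(OCCO1)Cc1cc(OC)cc(F)c1C(=O)Oc1cc(O)c2c(c1OCc1ccccc1)C[C@]1(CCC[C@@H](C)O1)OC2=O | intermediate
29 | (3S,6'R)-5,8-dihydroxy-6'-methyl-1-oxospiro[isochromane-3,2'-oxan]-6-yl 2-fluoro-4-methoxy-6-[(2-pentyl-1,3-dioxolan-2-yl)methyl]benzoate | CCCCCC1(OCCO1)Cc1cc(OC)cc(F)c1C(=O)Oc1cc(O)c2c(c1O)C[C@]1(CCC[C@@H](C)O1)OC2=O | intermediate
30 | ethylene ketal of the target (depsidone with 2-pentyl-1,3-dioxolan-2-ylmethyl side chain, S spiro carbon, R carbinol) | CCCCCC1(OCCO1)Cc1cc(OC)cc2c1C(=O)Oc1cc(O)c3c(c1O2)C[C@]1(CCC[C@@H](C)O1)OC3=O | intermediate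
31 | CNP0301127.1 (depsidone with 2-oxoheptyl side chain, S spiro carbon, R carbinol) | CCCCCC(=O)Cc1cc(OC)cc2c1C(=O)Oc1cc(O)c3c(c1O2)C[C@]1(CCC[C@@H](C)O1)OC3=O | target

## Step count and least certain steps

Total step count: 18. Longest linear sequence: 11 steps (steps 3, 4, 5, 7, 8, 9, 10, 15, 16, 17, 18).

Step 8 (key step). What may go wrong is loss of site selectivity: conjugate attack of the diene terminus at C5 of the diynoate, or ring closure onto the ester carbonyl in place of the ketene acetal carbon. Thermal oligomerisation of the diynoate and hydrolytic loss of the diene before it reacts are also possible. The reasons are that the benzyloxy group adds bulk at the nucleophilic terminus and that the β-carbon of 12 carries a second alkyne. The fallback sets out from 3, 11 and 9 and comes back at 15. Diene 3 would be combined with the smaller and more electrophilic bromoalkynoate 11 (toluene, 60 °C, then cold dilute HCl) to give methyl 3-(benzyloxy)-2-bromo-4,6-dihydroxybenzoate F1, with bromine where the alkyne is needed. A copper-free Sonogashira coupling of F1 with alkyne 9 (PdCl2(MeCN)2, XPhos, Cs2CO3, MeCN, 70 °C) would then give 15. This moves the second alkyne from the dienophile to a cross-coupling and removes the competition between two triple bonds.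

Step 17. What may go wrong is a base-induced 1,2-acyl shift of the ring A aroyl group from O6 to the neighbouring O5 before substitution. The O6 phenoxide would then close the regioisomeric depsidone. The substitution itself may also be slow, because the fluoride is activated by one ester only. The fallback sets out from 18 and 24 and comes back at 30; it forms the ether first, so that no acyl group is on ring B when base is present.
- Hydrogenolysis of 18 (H2, Pd/C) would give (3S,6'R)-5,6,8-trihydroxy-6'-methylspiro[isochromane-3,2'-oxan]-1-one F2.
- Benzylation of its most acidic hydroxyl, para to the lactone carbonyl (BnBr, one equivalent, KHCO3, DMF), would give (3S,6'R)-6-(benzyloxy)-5,8-dihydroxy-6'-methylspiro[isochromane-3,2'-oxan]-1-one F3.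
- Bromide 24 would be lithiated as in step 14 and formylated with DMF to give 2-fluoro-4-methoxy-6-[(2-pentyl-1,3-dioxolan-2-yl)methyl]benzaldehyde F4, whose fluoride is more strongly activated.
- Intermolecular substitution of F4 by the C5 phenoxide of F3 (K2CO3, DMF, 90 °C) would give 2-{[(3S,6'R)-6-(benzyloxy)-8-hydroxy-6'-methyl-1-oxospiro[isochromane-3,2'-oxan]-5-yl]oxy}-4-methoxy-6-[(2-pentyl-1,3-dioxolan-2-yl)methyl]benzaldehyde F5.
- Pinnick oxidation (NaClO2, NaH2PO4, 2-methylbut-2-ene, t-BuOH/H2O) would give the corresponding benzoic acid F6.
- Hydrogenolysis would give 2-{[(3S,6'R)-6,8-dihydroxy-6'-methyl-1-oxospiro[isochromane-3,2'-oxan]-5-yl]oxy}-4-methoxy-6-[(2-pentyl-1,3-dioxolan-2-yl)methyl]benzoic acid F7.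
- Lactonisation of F7 onto O6 (2-chloro-1-methylpyridinium iodide, Et3N, CH2Cl2, high dilution) would give 30.

Step 10. What may go wrong is diversion of the gold-activated alkyne: 5-exo attack of the ester carbonyl to an alkylidene phthalide, attack of the neighbouring benzyl ether oxygen with benzyl transfer to a benzofuran, or incomplete loss of the methyl group. The cause is that three oxygen nucleophiles sit within reach of the alkyne. The fallback sets out from 16 and comes back at 18, and it uses Brønsted acid only. Saponification of 16 (LiOH, THF/H2O, 50 °C) would give 3-(benzyloxy)-4,6-dihydroxy-2-[(6R)-6-hydroxyhept-1-yn-1-yl]benzoic acid F8. Treatment with catalytic TfOH in CH2Cl2 should close the acid in the 6-endo mode to 5-(benzyloxy)-6,8-dihydroxy-3-[(4R)-4-hydroxypentyl]-1H-isochromen-1-one F9. Under the same acid, or with camphorsulfonic acid, the side-chain hydroxyl should add to C3 of the protonated enol lactone of F9 and give 18 under thermodynamic control.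

Step 7. What may go wrong is consumption of the bromoalkynoate by conjugate addition of the amine, and homocoupling of either partner, because 11 is a strong Michael acceptor. The fallback sets out from 9 and comes back at 12, and it introduces the ester last. Bromination of 9 (N-bromosuccinimide, AgNO3, acetone) would give (R)-[(7-bromohept-6-yn-2-yl)oxy](tert-butyl)dimethylsilane F10. A classical Cadiot–Chodkiewicz coupling with triethylsilylacetylene (CuCl, NH2OH·HCl, n-BuNH2, H2O/CH2Cl2, 0 °C) would give (R)-tert-butyldimethyl{[9-(triethylsilyl)nona-6,8-diyn-2-yl]oxy}silane F11. Methanolysis (K2CO3, MeOH) would give (R)-tert-butyldimethyl(nona-6,8-diyn-2-yloxy)silane F12. Deprotonation with n-BuLi at −78 °C and quenching with methyl chloroformate would give 12.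

## Further compounds

F1 | step 8 | methyl 3-(benzyloxy)-2-bromo-4,6-dihydroxybenzoate | COC(=O)c1c(O)cc(O)c(OCc2ccccc2)c1Br
F2 | step 17 | (3S,6'R)-5,6,8-trihydroxy-6'-methylspiro[isochromane-3,2'-oxan]-1-one | Oc1cc(O)c2c(c1O)C[C@]1(CCC[C@@H](C)O1)OC2=O
F3 | step 17 | (3S,6'R)-6-(benzyloxy)-5,8-dihydroxy-6'-methylspiro[isochromane-3,2'-oxan]-1-one | c1ccccc1COc1cc(O)c2c(c1O)C[C@]1(CCC[C@@H](C)O1)OC2=O
F4 | step 17 | 2-fluoro-4-methoxy-6-[(2-pentyl-1,3-dioxolan-2-yl)methyl]benzaldehyde | CCCCCC1(OCCO1)Cc1cc(OC)cc(F)c1C=O
F5 | step 17 | 2-{[(3S,6'R)-6-(benzyloxy)-8-hydroxy-6'-methyl-1-oxospiro[isochromane-3,2'-oxan]-5-yl]oxy}-4-methoxy-6-[(2-pentyl-1,3-dioxolan-2-yl)methyl]benzaldehyde | CCCCCC1(OCCO1)Cc1cc(OC)cc(Oc2c(OCc3ccccc3)cc(O)c3c2C[C@]2(CCC[C@@H](C)O2)OC3=O)c1C=O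
F6 | step 17 | 2-{[(3S,6'R)-6-(benzyloxy)-8-hydroxy-6'-methyl-1-oxospiro[isochromane-3,2'-oxan]-5-yl]oxy}-4-methoxy-6-[(2-pentyl-1,3-dioxolan-2-yl)methyl]benzoic acid | CCCCCC1(OCCO1)Cc1cc(OC)cc(Oc2c(OCc3ccccc3)cc(O)c3c2C[C@]2(CCC[C@@H](C)O2)OC3=O)c1C(=O)O
F7 | step 17 | 2-{[(3S,6'R)-6,8-dihydroxy-6'-methyl-1-oxospiro[isochromane-3,2'-oxan]-5-yl]oxy}-4-methoxy-6-[(2-pentyl-1,3-dioxolan-2-yl)methyl]benzoic acid | CCCCCC1(OCCO1)Cc1cc(OC)cc(Oc2c(O)cc(O)c3c2C[C@]2(CCC[C@@H](C)O2)OC3=O)c1C(=O)O
F8 | step 10 | 3-(benzyloxy)-4,6-dihydroxy-2-[(6R)-6-hydroxyhept-1-yn-1-yl]benzoic acid | OC(=O)c1c(O)cc(O)c(OCc2ccccc2)c1C#CCCC[C@@H](C)O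
F9 | step 10 | 5-(benzyloxy)-6,8-dihydroxy-3-[(4R)-4-hydroxypentyl]-1H-isochromen-1-one | O=C1OC(CCC[C@@H](C)O)=Cc2c(OCc3ccccc3)c(O)cc(O)c12
F10 | step 7 | (R)-[(7-bromohept-6-yn-2-yl)oxy](tert-butyl)dimethylsilane | BrC#CCCC[C@@H](C)O[Si](C)(C)C(C)(C)C
F11 | step 7 | (R)-tert-butyldimethyl{[9-(triethylsilyl)nona-6,8-diyn-2-yl]oxy}silane | CC[Si](CC)(CC)C#CC#CCCC[C@@H](C)O[Si](C)(C)C(C)(C)C
F12 | step 7 | (R)-tert-butyldimethyl(nona-6,8-diyn-2-yloxy)silane | C#CC#CCCC[C@@H](C)O[Si](C)(C)C(C)(C)C
A1 | alternative 1 | (3S,6'R)-6,8-dihydroxy-5-{2-iodo-5-methoxy-3-[(2-pentyl-1,3-dioxolan-2-yl)methyl]phenoxy}-6'-methylspiro[isochromane-3,2'-oxan]-1-one | CCCCCC1(OCCO1)Cc1cc(OC)cc(Oc2c(O)cc(O)c3c2C[C@]2(CCC[C@@H](C)O2)OC3=O)c1I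
A2 | alternative 1 | depsidone with dioxolane-masked side chain (same structure as 30) | CCCCCC1(OCCO1)Cc1cc(OC)cc2c1C(=O)Oc1cc(O)c3c(c1O2)C[C@]1(CCC[C@@H](C)O1)OC3=O
A3 | alternative 2 | methyl 4,6-bis(benzyloxy)-3-(methoxymethoxy)-2-methylbenzoate | COC(=O)c1c(C)c(OCOC)c(OCc2ccccc2)cc1OCc1ccccc1
A4 | alternative 2 | (R)-6-methyltetrahydro-2H-pyran-2-one | C[C@@H]1CCCC(=O)O1
A5 | alternative 2 | (3S,6'R)-6,8-bis(benzyloxy)-5-(methoxymethoxy)-6'-methylspiro[isochromane-3,2'-oxan]-1-one | COCOc1c(OCc2ccccc2)cc(OCc2ccccc2)c2c1C[C@]1(CCC[C@@H](C)O1)OC2=O
A6 | alternative 3 | 5-methoxy-3-[(2-pentyl-1,3-dioxolan-2-yl)methyl]-2-(trimethylsilyl)phenyl trifluoromethanesulfonate | CCCCCC1(OCCO1)Cc1cc(OC)cc(OS(=O)(=O)C(F)(F)F)c1[Si](C)(C)C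
A7 | alternative 3 | (3S,6'R)-6,8-bis(benzyloxy)-5-hydroxy-6'-methylspiro[isochromane-3,2'-oxan]-1-one | Oc1c(OCc2ccccc2)cc(OCc2ccccc2)c2c1C[C@]1(CCC[C@@H](C)O1)OC2=O
A8 | alternative 3 | 2-{[(3S,6'R)-6,8-bis(benzyloxy)-6'-methyl-1-oxospiro[isochromane-3,2'-oxan]-5-yl]oxy}-4-methoxy-6-[(2-pentyl-1,3-dioxolan-2-yl)methyl]benzoic acid | CCCCCC1(OCCO1)Cc1cc(OC)cc(Oc2c(OCc3ccccc3)cc(OCc3ccccc3)c3c2C[C@]2(CCC[C@@H](C)O2)OC3=O)c1C(=O)O
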